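**Retrosynthetic overview** (atom labels follow the geranylfarnesyl chain: ring = C1–C14, C3 carries CO2Me, C14 is the stereocentre, side chain = C15–C19)
- The only ring (14-membered) is closed last, at C2=C3, by an intramolecular Horner–Wadsworth–Emmons reaction of a phosphonoester aldehyde.
- C1–C14, the C14 stereocentre and the E-C15=C16 alkene come from one Claisen rearrangement of the vinyl ether of an (R)-allylic alcohol (1,3-chirality transfer).
- The (R)-carbinol (C16) comes from enantioselective linear prenylation of an E-enal made by SeO2 oxidation of the terminal E-methyl group.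
- Key bond C4–C5: the zinc homoenolate of methyl propanoate (ester β-carbanion) alkylates (2E,6E)-farnesyl chloride, joining two carbons that are both normally electrophilic; C-phosphonylation at C3 follows.

Assumptions: farnesyl chloride, methyl 3-bromopropanoate and the reverse-prenyl pinacol boronate are bought (the boronate is otherwise one step from prenylmagnesium chloride and i-PrOBpin). All phosphorus-bearing intermediates are about 1:1 epimer mixtures at the P-bearing carbon, which is destroyed in the last step. (R)-TRIP is taken by analogy to give Re-face attack; if the sense proves opposite, the S acid is used.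

Step 1
Reactants: 1 (2E,6E)-farnesyl chloride; 2 methyl 3-bromopropanoate
Product: 4 methyl (5E,9E)-6,10,14-trimethylpentadeca-5,9,13-trienoate, via zinc homoenolate 3 (not isolated)
Conditions: 2, Zn dust, LiCl, THF, 50 °C; then 1, CoBr2 (10 mol%), THF/NMP, −10 °C to rt (3 used at 2 equiv)
Reagents that add atoms: none
Why: Zinc insertion turns the ester β-carbon into a nucleophile (homoenolate, d3 synthon), and cobalt-catalysed Negishi-type allylation of functionalised alkylzincs with primary allylic chlorides proceeds SN2 with retention of the E alkene, so the ester β-carbon (C4) and the allylic carbon (C5), both innately electrophilic, are joined in one step with no stereocentre formed.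

Step 2
Reactants: 4 methyl (5E,9E)-6,10,14-trimethylpentadeca-5,9,13-trienoate
Product: 6 methyl (5E,9E)-2-(diethoxyphosphoryl)-6,10,14-trimethylpentadeca-5,9,13-trienoate, via C-phosphonite 5 (not isolated)
Conditions: LDA (2.2 equiv), THF, −78 °C; ClP(OEt)2, −78 to 0 °C; then 30% H2O2, 0 °C
Reagents that add atoms: diethyl chlorophosphite, CCOP(Cl)OCC; hydrogen peroxide, OO
Why: C-phosphinylation of the lithium ester enolate with the soft P(III) chloride followed by P(III) to P(V) oxidation installs the phosphonate for the final olefination; the new C–P stereocentre is racemic and is destroyed in step 6.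

Step 3
Reactants: 6 methyl (5E,9E)-2-(diethoxyphosphoryl)-6,10,14-trimethylpentadeca-5,9,13-trienoate
Product: 8 methyl (5E,9E,13E)-2-(diethoxyphosphoryl)-6,10,14-trimethyl-15-oxopentadeca-5,9,13-trienoate, via allylic alcohol 7 (not isolated)
Conditions: SeO2 (0.3 equiv), t-BuOOH (2.5 equiv), salicylic acid (0.1 equiv), CH2Cl2, 0 °C to rt; then MnO2, CH2Cl2, rt
Reagents that add atoms: tert-butyl hydroperoxide, CC(C)(C)OO
Why: Catalytic SeO2/t-BuOOH allylic oxidation (ene reaction then [2,3]-shift) attacks the E-methyl of the terminal trisubstituted alkene, and MnO2 converges the alcohol/aldehyde mixture to the E-enal (moderate yield expected, starting material recycled).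

Step 4
Reactants: 8 methyl (5E,9E,13E)-2-(diethoxyphosphoryl)-6,10,14-trimethyl-15-oxopentadeca-5,9,13-trienoate; 9 4,4,5,5-tetramethyl-2-(2-methylbut-3-en-2-yl)-1,3,2-dioxaborolane
Product: 11 methyl (5E,9E,13E,15R)-2-(diethoxyphosphoryl)-15-hydroxy-6,10,14,18-tetramethylnonadeca-5,9,13,17-tetraenoate, via pinacol borate 10 (not isolated)
Conditions: (R)-TRIP (10 mol%), 4 Å MS, PhMe, −30 to 0 °C; aq. NaHCO3 work-up
Reagents that add atoms: none
Why: Proposed new method: chiral-phosphoric-acid-catalysed allylboration with the tertiary (reverse-prenyl) boronate, in which the closed six-membered chair transition state forces bonding at the unsubstituted γ-CH2 (so a linear prenyl group is delivered) while the BINOL phosphate hydrogen-bonds the boronate oxygen and the formyl C–H and exposes the Re face of the enal to set the 15R carbinol; the closest known reaction type is the phosphoric-acid-catalysed allyl- and crotylboration of aldehydes, including enals, with pinacol allylboronates.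

Step 5
Reactants: 11 methyl (5E,9E,13E,15R)-2-(diethoxyphosphoryl)-15-hydroxy-6,10,14,18-tetramethylnonadeca-5,9,13,17-tetraenoate
Product: 13 methyl (5E,9E,13R)-2-(diethoxyphosphoryl)-6,10-dimethyl-13-[(2E)-6-methylhepta-2,5-dien-2-yl]-15-oxopentadeca-5,9-dienoate, via allyl vinyl ether 12 (not isolated)
Conditions: Hg(OAc)2 (0.3 equiv), ethyl vinyl ether, reflux; evaporate; then PhMe, 120 °C (sealed tube)
Reagents that add atoms: ethyl vinyl ether, C=COCC
Why: Hg(II)-catalysed transvinylation followed by Claisen [3,3] rearrangement through a chair transition state with the prenyl CH2 equatorial forms C1–C14 suprafacially, so the 15R carbinol of the E-allylic alcohol is transferred to the new R stereocentre of the target, the trisubstituted alkene is formed E, and the aldehyde is unveiled.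

Step 6
Reactants: 13 methyl (5E,9E,13R)-2-(diethoxyphosphoryl)-6,10-dimethyl-13-[(2E)-6-methylhepta-2,5-dien-2-yl]-15-oxopentadeca-5,9-dienoate
Product: 14 methyl (1E,4R,7E,11E)-7,11-dimethyl-4-[(2E)-6-methylhepta-2,5-dien-2-yl]cyclotetradeca-1,7,11-triene-1-carboxylate (target)
Conditions: LiCl, DBU, MeCN, 2 mM (syringe-pump addition), rt
Reagents that add atoms: none
Why: Intramolecular Horner–Wadsworth–Emmons olefination (Masamune–Roush conditions, high dilution) closes the 14-membered ring and the α-alkyl phosphonoacetate gives the E enoate (ester trans to the ring CH2 from the aldehyde), while the stereocentre is β to the aldehyde and cannot epimerise.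

**Compound list**
1 | (2E,6E)-farnesyl chloride [(2E,6E)-1-chloro-3,7,11-trimethyldodeca-2,6,10-triene] | ClC/C=C(C)/CC/C=C(C)/CCC=C(C)C | starting material
2 | methyl 3-bromopropanoate | COC(=O)CCBr | starting material
3 | (3-methoxy-3-oxopropyl)zinc bromide | COC(=O)CC[Zn]Br | intermediate
4 | methyl (5E,9E)-6,10,14-trimethylpentadeca-5,9,13-trienoate | COC(=O)CCC/C=C(C)/CC/C=C(C)/CCC=C(C)C | intermediate
5 | methyl (5E,9E)-2-(diethoxyphosphanyl)-6,10,14-trimethylpentadeca-5,9,13-trienoate | COC(=O)C(P(OCC)OCC)CC/C=C(C)/CC/C=C(C)/CCC=C(C)C | intermediate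
6 | methyl (5E,9E)-2-(diethoxyphosphoryl)-6,10,14-trimethylpentadeca-5,9,13-trienoate | COC(=O)C(P(=O)(OCC)OCC)CC/C=C(C)/CC/C=C(C)/CCC=C(C)C | intermediate
7 | methyl (5E,9E,13E)-2-(diethoxyphosphoryl)-15-hydroxy-6,10,14-trimethylpentadeca-5,9,13-trienoate | COC(=O)C(P(=O)(OCC)OCC)CC/C=C(C)/CC/C=C(C)/CC/C=C(C)/CO | intermediate
8 | methyl (5E,9E,13E)-2-(diethoxyphosphoryl)-6,10,14-trimethyl-15-oxopentadeca-5,9,13-trienoate | COC(=O)C(P(=O)(OCC)OCC)CC/C=C(C)/CC/C=C(C)/CC/C=C(C)/C=O | intermediate
9 | 4,4,5,5-tetramethyl-2-(2-methylbut-3-en-2-yl)-1,3,2-dioxaborolane | C=CC(C)(C)B1OC(C)(C)C(C)(C)O1 | starting material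
10 | methyl (5E,9E,13E,15R)-2-(diethoxyphosphoryl)-6,10,14,18-tetramethyl-15-[(4,4,5,5-tetramethyl-1,3,2-dioxaborolan-2-yl)oxy]nonadeca-5,9,13,17-tetraenoate | COC(=O)C(P(=O)(OCC)OCC)CC/C=C(C)/CC/C=C(C)/CC/C=C(C)/[C@H](OB1OC(C)(C)C(C)(C)O1)CC=C(C)C | intermediate
11 | methyl (5E,9E,13E,15R)-2-(diethoxyphosphoryl)-15-hydroxy-6,10,14,18-tetramethylnonadeca-5,9,13,17-tetraenoate | COC(=O)C(P(=O)(OCC)OCC)CC/C=C(C)/CC/C=C(C)/CC/C=C(C)/[C@H](O)CC=C(C)C | intermediate
12 | methyl (5E,9E,13E,15R)-2-(diethoxyphosphoryl)-15-(ethenyloxy)-6,10,14,18-tetramethylnonadeca-5,9,13,17-tetraenoate | COC(=O)C(P(=O)(OCC)OCC)CC/C=C(C)/CC/C=C(C)/CC/C=C(C)/[C@H](OC=C)CC=C(C)C | intermediate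
13 | methyl (5E,9E,13R)-2-(diethoxyphosphoryl)-6,10-dimethyl-13-[(2E)-6-methylhepta-2,5-dien-2-yl]-15-oxopentadeca-5,9-dienoate | O=CC[C@H](/C(C)=C/CC=C(C)C)CC/C(C)=C/CC/C(C)=C/CCC(P(=O)(OCC)OCC)C(=O)OC | intermediate
14 | methyl (1E,4R,7E,11E)-7,11-dimethyl-4-[(2E)-6-methylhepta-2,5-dien-2-yl]cyclotetradeca-1,7,11-triene-1-carboxylate | COC(=O)/C1=C/C[C@H](/C(C)=C/CC=C(C)C)CC/C(C)=C/CC/C(C)=C/CC1 | target

**Total step count:** 6. **Longest linear sequence:** 6 (1 to 14).

**Steps most likely to fail, with fallbacks**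

Step 1 (sluggish transfer from the alkylzinc bromide, or SN2′ leakage). The fallback sets out from 1 and returns at 4, using a masked aldehyde homoenolate as a Grignard reagent instead of the zinc ester homoenolate. Commercial [2-(1,3-dioxolan-2-yl)ethyl]magnesium bromide and 1 with catalytic Li2CuCl4 (THF, −20 °C, α-selective coupling) give 2-[(4E,8E)-5,9,13-trimethyltetradeca-4,8,12-trien-1-yl]-1,3-dioxolane F1. Aqueous AcOH/THF unmasks (5E,9E)-6,10,14-trimethylpentadeca-5,9,13-trienal F2. Pinnick oxidation (NaClO2, NaH2PO4, 2-methyl-2-butene) gives (5E,9E)-6,10,14-trimethylpentadeca-5,9,13-trienoic acid F3, and TMSCHN2 in MeOH/PhMe returns ester 4.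

Step 3 (low conversion and competing oxidation at the internal allylic positions). The fallback sets out from 6 and returns at 8 by degrading the terminal alkene and rebuilding the enal. NBS in THF–H2O at 0 °C (terminal-selective) gives methyl (5E,9E)-13-bromo-2-(diethoxyphosphoryl)-14-hydroxy-6,10,14-trimethylpentadeca-5,9-dienoate F4. K2CO3 in MeOH closes it to methyl (5E,9E)-2-(diethoxyphosphoryl)-12-(3,3-dimethyloxiran-2-yl)-6,10-dimethyldodeca-5,9-dienoate F5. HIO4·2H2O in THF/Et2O cleaves this to methyl (5E,9E)-2-(diethoxyphosphoryl)-6,10-dimethyl-13-oxotrideca-5,9-dienoate F6. Wittig reaction with 2-(triphenylphosphoranylidene)propanal (PhMe, 80 °C) then gives E-enal 8.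

Step 4 (low rate or ee with the hindered tertiary boronate and an α-branched enal). The fallback sets out from 8 and returns at 11, setting the carbinol by reagent-controlled ketone reduction instead. Uncatalysed allylboration of 8 with 9 (PhMe, 60 °C) gives racemic methyl (5E,9E,13E)-2-(diethoxyphosphoryl)-6,10,14,18-tetramethyl-15-[(4,4,5,5-tetramethyl-1,3,2-dioxaborolan-2-yl)oxy]nonadeca-5,9,13,17-tetraenoate F7. Work-up hydrolyses it to racemic methyl (5E,9E,13E)-2-(diethoxyphosphoryl)-15-hydroxy-6,10,14,18-tetramethylnonadeca-5,9,13,17-tetraenoate F8. NaHCO3-buffered Dess–Martin oxidation gives methyl (5E,9E,13E)-2-(diethoxyphosphoryl)-6,10,14,18-tetramethyl-15-oxononadeca-5,9,13,17-tetraenoate F9, used at once to avoid alkene migration. (S)-Me-CBS (20 mol%) with catecholborane in PhMe at −78 °C (alkenyl as the large group) then gives 11.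

Further compounds
F1 | step 1 | 2-[(4E,8E)-5,9,13-trimethyltetradeca-4,8,12-trien-1-yl]-1,3-dioxolane | C1COC(O1)CCC/C=C(C)/CC/C=C(C)/CCC=C(C)C
F2 | step 1 | (5E,9E)-6,10,14-trimethylpentadeca-5,9,13-trienal | O=CCCC/C=C(C)/CC/C=C(C)/CCC=C(C)C
F3 | step 1 | (5E,9E)-6,10,14-trimethylpentadeca-5,9,13-trienoic acid | OC(=O)CCC/C=C(C)/CC/C=C(C)/CCC=C(C)C
F4 | step 3 | methyl (5E,9E)-13-bromo-2-(diethoxyphosphoryl)-14-hydroxy-6,10,14-trimethylpentadeca-5,9-dienoate | COC(=O)C(P(=O)(OCC)OCC)CC/C=C(C)/CC/C=C(C)/CCC(Br)C(C)(C)O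
F5 | step 3 | methyl (5E,9E)-2-(diethoxyphosphoryl)-12-(3,3-dimethyloxiran-2-yl)-6,10-dimethyldodeca-5,9-dienoate | COC(=O)C(P(=O)(OCC)OCC)CC/C=C(C)/CC/C=C(C)/CCC1OC1(C)C
F6 | step 3 | methyl (5E,9E)-2-(diethoxyphosphoryl)-6,10-dimethyl-13-oxotrideca-5,9-dienoate | COC(=O)C(P(=O)(OCC)OCC)CC/C=C(C)/CC/C=C(C)/CCC=O
F7 | step 4 | methyl (5E,9E,13E)-2-(diethoxyphosphoryl)-6,10,14,18-tetramethyl-15-[(4,4,5,5-tetramethyl-1,3,2-dioxaborolan-2-yl)oxy]nonadeca-5,9,13,17-tetraenoate (racemic) | COC(=O)C(P(=O)(OCC)OCC)CC/C=C(C)/CC/C=C(C)/CC/C=C(C)/C(OB1OC(C)(C)C(C)(C)O1)CC=C(C)C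
F8 | step 4 | methyl (5E,9E,13E)-2-(diethoxyphosphoryl)-15-hydroxy-6,10,14,18-tetramethylnonadeca-5,9,13,17-tetraenoate (racemic) | COC(=O)C(P(=O)(OCC)OCC)CC/C=C(C)/CC/C=C(C)/CC/C=C(C)/C(O)CC=C(C)C
F9 | step 4 | methyl (5E,9E,13E)-2-(diethoxyphosphoryl)-6,10,14,18-tetramethyl-15-oxononadeca-5,9,13,17-tetraenoate | COC(=O)C(P(=O)(OCC)OCC)CC/C=C(C)/CC/C=C(C)/CC/C=C(C)/C(=O)CC=C(C)C
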